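**Retrosynthetic overview**
- The all-E triene is cut between C2' and C3' (Stille coupling): a core-bound (E)-vinylstannane plus an (E,E)-iododienamide that already carries the aminocyclopentenone.
- The enamide C–N bond is cut next (Cu-catalysed N-vinylation): an α-iodoenone core plus the primary amide of the branched side chain.
- The core comes from the achiral p-quinol made from p-benzoquinone and a silyl acetylide. A silanol tethered to the tertiary OH adds to one enone arm (new desymmetrisation) and sets the cis-diol.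
- The side-chain amide comes from n-butylboronic acid by two reagent-controlled boronic ester homologations (anti-1,3-dimethyl), Zweifel vinylation and cross-metathesis with acrylamide. The iododienamide comes from Takai olefination and acylation of the amine made from cyclopentane-1,3-dione.
- No carbocycle is built: both rings are bought. The only ring closure is the temporary dioxasilolane (step 9), opened again in step 17.

Assumption: methyl (E)-4-oxobut-2-enoate and both sparteine enantiomers are bought; in the new step the catalyst is defined as the pseudoenantiomer that gives the series shown.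

**Step 1**
Reactants: 1 n-butylboronic acid
Product: 2 2-butyl-4,4,5,5-tetramethyl-1,3,2-dioxaborolane
Conditions: pinacol, MgSO4, Et2O, rt
Reagents that add atoms: pinacol CC(C)(O)C(C)(C)O
Why: Boronic ester formation by condensation with a 1,2-diol goes to completion once water is removed; no stereocentre.

**Step 2**
Reactants: 2 2-butyl-4,4,5,5-tetramethyl-1,3,2-dioxaborolane
Product: 4 (S)-2-(hexan-2-yl)-4,4,5,5-tetramethyl-1,3,2-dioxaborolane, via lithium boronate complex 3 (not isolated)
Conditions: ethyl 2,4,6-triisopropylbenzoate, s-BuLi, (+)-sparteine, Et2O, −78 °C; add 2; then 35 °C; 1 M HCl work-up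
Reagents that add atoms: ethyl 2,4,6-triisopropylbenzoate CCOC(=O)c1c(C(C)C)cc(C(C)C)cc1C(C)C
Why: Lithiation–borylation (Hoppe-type asymmetric deprotonation, then 1,2-metallate rearrangement): (+)-sparteine gives the (R)-α-lithio benzoate, boron adds with retention and butyl migrates anti to the benzoate (inversion), which sets the (S) centre.

**Step 3**
Reactants: 4 (S)-2-(hexan-2-yl)-4,4,5,5-tetramethyl-1,3,2-dioxaborolane
Product: 6 (R)-4,4,5,5-tetramethyl-2-(2-methylhexyl)-1,3,2-dioxaborolane, via chloromethyl boronate complex 5 (not isolated)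
Conditions: BrCH2Cl, n-BuLi, Et2O, −78 °C → rt
Reagents that add atoms: bromochloromethane ClCBr
Why: Matteson homologation: LiCH2Cl made in situ adds to boron and the secondary alkyl group migrates with retention (the descriptor changes from S to R only through CIP priorities).

**Step 4**
Reactants: 6 (R)-4,4,5,5-tetramethyl-2-(2-methylhexyl)-1,3,2-dioxaborolane
Product: 8 4,4,5,5-tetramethyl-2-[(2R,4S)-4-methyloctan-2-yl]-1,3,2-dioxaborolane, via lithium boronate complex 7 (not isolated)
Conditions: ethyl 2,4,6-triisopropylbenzoate, s-BuLi, (−)-sparteine, Et2O, −78 °C; add 6; then 35 °C; 1 M HCl work-up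
Reagents that add atoms: ethyl 2,4,6-triisopropylbenzoate CCOC(=O)c1c(C(C)C)cc(C(C)C)cc1C(C)C
Why: Second lithiation–borylation under reagent control: (−)-sparteine gives the (S)-α-lithio benzoate, and retention at boron followed by invertive migration sets the (R) centre, anti to the first methyl group.

**Step 5**
Reactants: 8 4,4,5,5-tetramethyl-2-[(2R,4S)-4-methyloctan-2-yl]-1,3,2-dioxaborolane
Product: 11 (3R,5S)-3,5-dimethylnon-1-ene, via vinyl boronate complex 9 (not isolated), via β-iodo boronic ester 10 (not isolated)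
Conditions: CH2=CHMgBr, THF/DMSO (1:1), rt; then I2, then NaOMe, MeOH, 0 °C
Reagents that add atoms: vinylmagnesium bromide C=C[Mg]Br
Why: Zweifel olefination: iodine triggers 1,2-migration of the secondary alkyl group with retention, and methoxide then causes anti-elimination of boron and iodide to give the terminal alkene.

**Step 6**
Reactants: 11 (3R,5S)-3,5-dimethylnon-1-ene; 12 acrylamide
Product: 13 (2E,4R,6S)-4,6-dimethyldec-2-enamide
Conditions: Hoveyda–Grubbs II (5 mol %), acrylamide (3 equiv), CH2Cl2, 40 °C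
Reagents that add atoms: none
Why: Olefin cross-metathesis of a terminal alkene with an electron-poor acrylamide is selective for the cross product and gives the E-enamide; the allylic stereocentre is untouched.

**Step 7**
Reactants: 14 1,4-benzoquinone; 15 ethynyltrimethylsilane
Product: 17 4-hydroxy-4-[(trimethylsilyl)ethynyl]cyclohexa-2,5-dien-1-one, via lithium (trimethylsilyl)acetylide 16 (not isolated)
Conditions: n-BuLi, THF, −78 °C; add to 14 (1.0 equiv), THF, −78 °C; aq NH4Cl
Reagents that add atoms: none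
Why: 1,2-Addition of a lithium acetylide to one quinone carbonyl (p-quinol synthesis); low temperature and 1:1 stoichiometry limit double addition, and the product is achiral.

**Step 8**
Reactants: 17 4-hydroxy-4-[(trimethylsilyl)ethynyl]cyclohexa-2,5-dien-1-one
Product: 19 4-{[di-tert-butyl(hydroxy)silyl]oxy}-4-[(trimethylsilyl)ethynyl]cyclohexa-2,5-dien-1-one, via silyl triflate 18 (not isolated)
Conditions: tBu2Si(OTf)2, 2,6-lutidine, CH2Cl2, 0 °C; then cold sat. aq NaHCO3
Reagents that add atoms: di-tert-butylsilyl bis(trifluoromethanesulfonate) CC(C)(C)[Si](OS(=O)(=O)C(F)(F)F)(OS(=O)(=O)C(F)(F)F)C(C)(C)C; water O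
Why: O-Silylation of the tertiary alcohol by the highly electrophilic silyl bis-triflate, then hydrolysis of the remaining Si–OTf, gives a hindered silanol that does not condense to a disiloxane.

**Step 9**
Reactants: 19 4-{[di-tert-butyl(hydroxy)silyl]oxy}-4-[(trimethylsilyl)ethynyl]cyclohexa-2,5-dien-1-one
Product: 20 (3aR,7aR)-2,2-di-tert-butyl-7a-[(trimethylsilyl)ethynyl]-3a,7a-dihydro-1,3,2-benzodioxasilol-5(4H)-one
Conditions: epi-quinine- or epi-quinidine-derived 3,5-bis(trifluoromethyl)phenyl thiourea (10 mol %, pseudoenantiomer giving the (3aR,7aR) product), toluene, −20 °C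
Reagents that add atoms: none
Why: Proposed new method: an enantioselective desymmetrising tethered silanoxy-Michael addition, in which the quinuclidine nitrogen hydrogen-bonds to (and partly deprotonates) the Si–OH, which is more acidic than a carbinol, while the thiourea binds the dienone carbonyl, so the silanol oxygen attacks one of the two enantiotopic β-carbons in a 5-exo-trig closure; the short O–Si–O tether can only close cis, so the quaternary carbinol centre (7a, R) and the new C–O centre (3a, R) are set together, and the closest known reaction types are the boronic acid hemiester oxa-Michael desymmetrisation of p-quinols, amine–thiourea-catalysed intramolecular oxa-Michael cyclisations of hydroxy enones and tethered silanol additions to alkenes.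

**Step 10**
Reactants: 20 (3aR,7aR)-2,2-di-tert-butyl-7a-[(trimethylsilyl)ethynyl]-3a,7a-dihydro-1,3,2-benzodioxasilol-5(4H)-one
Product: 21 (3aR,7aR)-2,2-di-tert-butyl-6-iodo-7a-[(trimethylsilyl)ethynyl]-3a,7a-dihydro-1,3,2-benzodioxasilol-5(4H)-one
Conditions: I2, pyridine, CH2Cl2, 0 °C → rt
Reagents that add atoms: iodine II
Why: Johnson α-iodination of an enone (pyridine conjugate addition, enolate iodination, elimination) works on 4,4-disubstituted cyclohexenones and leaves the silyl alkyne and silylene alone.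

**Step 11**
Reactants: 22 cyclopentane-1,3-dione
Product: 23 2-(hydroxyimino)cyclopentane-1,3-dione
Conditions: NaNO2, aq HCl, 0 °C
Reagents that add atoms: sodium nitrite [Na+].[O-]N=O
Why: C-Nitrosation of the enolised 1,3-diketone followed by tautomerisation to the oxime.

**Step 12**
Reactants: 23 2-(hydroxyimino)cyclopentane-1,3-dione
Product: 24 2-amino-3-hydroxycyclopent-2-en-1-one hydrochloride
Conditions: H2 (1 atm), 10 % Pd/C, HCl, MeOH, rt
Reagents that add atoms: hydrogen chloride Cl
Why: Catalytic hydrogenation of an α-oximino ketone to the α-amino ketone, trapped as the hydrochloride of its stable enol so that it cannot self-condense.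

**Step 13**
Reactants: 25 methyl (2E)-4-oxobut-2-enoate
Product: 26 methyl (2E,4E)-5-iodopenta-2,4-dienoate
Conditions: CHI3, CrCl2, THF, 0 °C
Reagents that add atoms: iodoform IC(I)I
Why: Takai olefination: the gem-dichromium species from iodoform adds to the aldehyde and eliminates to the (E)-vinyl iodide.

**Step 14**
Reactants: 26 methyl (2E,4E)-5-iodopenta-2,4-dienoate
Product: 27 (2E,4E)-5-iodopenta-2,4-dienoic acid
Conditions: LiOH, THF/H2O, 0 °C → rt; then 1 M HCl
Reagents that add atoms: lithium hydroxide [Li+].[OH-]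
Why: Saponification of the methyl ester; the dienyl iodide is stable to cold aqueous hydroxide.

**Step 15**
Reactants: 27 (2E,4E)-5-iodopenta-2,4-dienoic acid; 24 2-amino-3-hydroxycyclopent-2-en-1-one hydrochloride
Product: 29 (2E,4E)-N-(2-hydroxy-5-oxocyclopent-1-en-1-yl)-5-iodopenta-2,4-dienamide, via acid chloride 28 (not isolated)
Conditions: (COCl)2, cat. DMF, CH2Cl2, 0 °C; then 24, Et3N, CH2Cl2/DMF, 0 °C → rt
Reagents that add atoms: none
Why: N-Acylation of the amine by the acid chloride; any O-acyl enol ester rearranges to the amide under Et3N (O→N acyl shift).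

**Step 16**
Reactants: 21 (3aR,7aR)-2,2-di-tert-butyl-6-iodo-7a-[(trimethylsilyl)ethynyl]-3a,7a-dihydro-1,3,2-benzodioxasilol-5(4H)-one; 13 (2E,4R,6S)-4,6-dimethyldec-2-enamide
Product: 30 (2E,4R,6S)-N-{(3aR,7aR)-2,2-di-tert-butyl-5-oxo-7a-[(trimethylsilyl)ethynyl]-3a,4,5,7a-tetrahydro-1,3,2-benzodioxasilol-6-yl}-4,6-dimethyldec-2-enamide
Conditions: CuI (10 mol %), trans-N,N′-dimethylcyclohexane-1,2-diamine (20 mol %), K2CO3, toluene, 60 °C
Reagents that add atoms: none
Why: Goldberg–Buchwald copper-catalysed N-vinylation: the activated C–I bond of the α-iodoenone adds to the Cu(I) amidate and C–N reductive elimination joins side chain and core; no stereocentre is touched (7a is quaternary and 3a is held cis by the silylene).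

**Step 17**
Reactants: 30 (2E,4R,6S)-N-{(3aR,7aR)-2,2-di-tert-butyl-5-oxo-7a-[(trimethylsilyl)ethynyl]-3a,4,5,7a-tetrahydro-1,3,2-benzodioxasilol-6-yl}-4,6-dimethyldec-2-enamide
Product: 31 (2E,4R,6S)-N-[(3R,4R)-3-ethynyl-3,4-dihydroxy-6-oxocyclohex-1-en-1-yl]-4,6-dimethyldec-2-enamide
Conditions: TBAF (3.5 equiv), AcOH (3.5 equiv), THF, 0 °C
Reagents that add atoms: none
Why: Fluoride cleaves both Si–O bonds of the silylene and the C(sp)–Si bond in one operation; the acetic acid buffer protects the β-hydroxy ketone from retro-aldol and elimination.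

**Step 18**
Reactants: 31 (2E,4R,6S)-N-[(3R,4R)-3-ethynyl-3,4-dihydroxy-6-oxocyclohex-1-en-1-yl]-4,6-dimethyldec-2-enamide
Product: 32 (2E,4R,6S)-N-{(3R,4R)-3,4-dihydroxy-6-oxo-3-[(E)-2-(tributylstannyl)ethenyl]cyclohex-1-en-1-yl}-4,6-dimethyldec-2-enamide
Conditions: Bu3SnH (1.2 equiv, slow addition), PdCl2(PPh3)2 (5 mol %), THF, 0 °C
Reagents that add atoms: tributyltin hydride CCCC[SnH](CCCC)CCCC
Why: Palladium-catalysed syn-hydrostannylation of a terminal alkyne: the fully substituted carbinol carbon steers tin to the terminal carbon, and syn addition gives the (E)-vinylstannane.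

**Step 19**
Reactants: 32 (2E,4R,6S)-N-{(3R,4R)-3,4-dihydroxy-6-oxo-3-[(E)-2-(tributylstannyl)ethenyl]cyclohex-1-en-1-yl}-4,6-dimethyldec-2-enamide; 29 (2E,4E)-N-(2-hydroxy-5-oxocyclopent-1-en-1-yl)-5-iodopenta-2,4-dienamide
Product: 33 (2E,4R,6S)-N-[(3S,4R)-3,4-dihydroxy-3-{(1E,3E,5E)-7-[(2-hydroxy-5-oxocyclopent-1-en-1-yl)amino]-7-oxohepta-1,3,5-trien-1-yl}-6-oxocyclohex-1-en-1-yl]-4,6-dimethyldec-2-enamide
Conditions: PdCl2(MeCN)2 (10 mol %), DMF, rt, dark
Reagents that add atoms: none
Why: Stille cross-coupling: transmetalation and reductive elimination go with retention at both sp2 carbons, so the all-E triene forms under neutral conditions that the free diol, β-hydroxy ketone and acidic aminocyclopentenone tolerate.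

**Compound list**
1 | n-butylboronic acid | CCCCB(O)O | starting material
2 | 2-butyl-4,4,5,5-tetramethyl-1,3,2-dioxaborolane | CCCCB1OC(C)(C)C(C)(C)O1 | intermediate
3 | lithium butyl(pinacolato)[(1R)-1-(2,4,6-triisopropylbenzoyloxy)ethyl]borate | [Li+].CCCC[B-]1(OC(C)(C)C(C)(C)O1)[C@H](C)OC(=O)c2c(C(C)C)cc(C(C)C)cc2C(C)C | intermediate
4 | (S)-2-(hexan-2-yl)-4,4,5,5-tetramethyl-1,3,2-dioxaborolane | CCCC[C@H](C)B1OC(C)(C)C(C)(C)O1 | intermediate
5 | lithium (chloromethyl)[(2S)-hexan-2-yl](pinacolato)borate | [Li+].CCCC[C@H](C)[B-]1(CCl)OC(C)(C)C(C)(C)O1 | intermediate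
6 | (R)-4,4,5,5-tetramethyl-2-(2-methylhexyl)-1,3,2-dioxaborolane | CCCC[C@H](C)CB1OC(C)(C)C(C)(C)O1 | intermediate
7 | lithium [(2R)-2-methylhexyl](pinacolato)[(1S)-1-(2,4,6-triisopropylbenzoyloxy)ethyl]borate | [Li+].CCCC[C@H](C)C[B-]1(OC(C)(C)C(C)(C)O1)[C@@H](C)OC(=O)c2c(C(C)C)cc(C(C)C)cc2C(C)C | intermediate
8 | 4,4,5,5-tetramethyl-2-[(2R,4S)-4-methyloctan-2-yl]-1,3,2-dioxaborolane | CCCC[C@H](C)C[C@@H](C)B1OC(C)(C)C(C)(C)O1 | intermediate
9 | bromomagnesium ethenyl[(2R,4S)-4-methyloctan-2-yl](pinacolato)borate | Br[Mg+].CCCC[C@H](C)C[C@@H](C)[B-]1(C=C)OC(C)(C)C(C)(C)O1 | intermediate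
10 | 2-[(3R,5S)-1-iodo-3,5-dimethylnonan-2-yl]-4,4,5,5-tetramethyl-1,3,2-dioxaborolane (both C2 epimers) | CCCC[C@H](C)C[C@@H](C)C(CI)B1OC(C)(C)C(C)(C)O1 | intermediate
11 | (3R,5S)-3,5-dimethylnon-1-ene | CCCC[C@H](C)C[C@@H](C)C=C | intermediate
12 | acrylamide | C=CC(N)=O | starting material
13 | (2E,4R,6S)-4,6-dimethyldec-2-enamide | CCCC[C@H](C)C[C@@H](C)/C=C/C(N)=O | intermediate
14 | 1,4-benzoquinone | O=C1C=CC(=O)C=C1 | starting material
15 | ethynyltrimethylsilane | C#C[Si](C)(C)C | starting material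
16 | lithium (trimethylsilyl)acetylide | [Li]C#C[Si](C)(C)C | intermediate
17 | 4-hydroxy-4-[(trimethylsilyl)ethynyl]cyclohexa-2,5-dien-1-one | O=C1C=CC(O)(C#C[Si](C)(C)C)C=C1 | intermediate
18 | 4-{[di-tert-butyl(trifluoromethanesulfonyloxy)silyl]oxy}-4-[(trimethylsilyl)ethynyl]cyclohexa-2,5-dien-1-one | O=C1C=CC(O[Si](OS(=O)(=O)C(F)(F)F)(C(C)(C)C)C(C)(C)C)(C#C[Si](C)(C)C)C=C1 | intermediate
19 | 4-{[di-tert-butyl(hydroxy)silyl]oxy}-4-[(trimethylsilyl)ethynyl]cyclohexa-2,5-dien-1-one | O=C1C=CC(O[Si](O)(C(C)(C)C)C(C)(C)C)(C#C[Si](C)(C)C)C=C1 | intermediate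
20 | (3aR,7aR)-2,2-di-tert-butyl-7a-[(trimethylsilyl)ethynyl]-3a,7a-dihydro-1,3,2-benzodioxasilol-5(4H)-one (cis-fused) | O=C1C=C[C@@](O2)(C#C[Si](C)(C)C)[C@H](O[Si]2(C(C)(C)C)C(C)(C)C)C1 | intermediate
21 | (3aR,7aR)-2,2-di-tert-butyl-6-iodo-7a-[(trimethylsilyl)ethynyl]-3a,7a-dihydro-1,3,2-benzodioxasilol-5(4H)-one | O=C1C(I)=C[C@@](O2)(C#C[Si](C)(C)C)[C@H](O[Si]2(C(C)(C)C)C(C)(C)C)C1 | intermediate
22 | cyclopentane-1,3-dione | O=C1CCC(=O)C1 | starting material
23 | 2-(hydroxyimino)cyclopentane-1,3-dione | ON=C1C(=O)CCC1=O | intermediate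
24 | 2-amino-3-hydroxycyclopent-2-en-1-one hydrochloride | NC1=C(O)CCC1=O.Cl | intermediate
25 | methyl (2E)-4-oxobut-2-enoate | COC(=O)/C=C/C=O | starting material
26 | methyl (2E,4E)-5-iodopenta-2,4-dienoate | COC(=O)/C=C/C=C/I | intermediate
27 | (2E,4E)-5-iodopenta-2,4-dienoic acid | OC(=O)/C=C/C=C/I | intermediate
28 | (2E,4E)-5-iodopenta-2,4-dienoyl chloride | ClC(=O)/C=C/C=C/I | intermediate
29 | (2E,4E)-N-(2-hydroxy-5-oxocyclopent-1-en-1-yl)-5-iodopenta-2,4-dienamide | I/C=C/C=C/C(=O)NC1=C(O)CCC1=O | intermediate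
30 | (2E,4R,6S)-N-{(3aR,7aR)-2,2-di-tert-butyl-5-oxo-7a-[(trimethylsilyl)ethynyl]-3a,4,5,7a-tetrahydro-1,3,2-benzodioxasilol-6-yl}-4,6-dimethyldec-2-enamide | CCCC[C@H](C)C[C@@H](C)/C=C/C(=O)NC1=C[C@@](O2)(C#C[Si](C)(C)C)[C@H](O[Si]2(C(C)(C)C)C(C)(C)C)CC1=O | intermediate
31 | (2E,4R,6S)-N-[(3R,4R)-3-ethynyl-3,4-dihydroxy-6-oxocyclohex-1-en-1-yl]-4,6-dimethyldec-2-enamide (cis-diol) | CCCC[C@H](C)C[C@@H](C)/C=C/C(=O)NC1=C[C@@](O)(C#C)[C@H](O)CC1=O | intermediate
32 | (2E,4R,6S)-N-{(3R,4R)-3,4-dihydroxy-6-oxo-3-[(E)-2-(tributylstannyl)ethenyl]cyclohex-1-en-1-yl}-4,6-dimethyldec-2-enamide | CCCC[C@H](C)C[C@@H](C)/C=C/C(=O)NC1=C[C@@](O)(/C=C/[Sn](CCCC)(CCCC)CCCC)[C@H](O)CC1=O | intermediate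
33 | (2E,4R,6S)-N-[(3S,4R)-3,4-dihydroxy-3-{(1E,3E,5E)-7-[(2-hydroxy-5-oxocyclopent-1-en-1-yl)amino]-7-oxohepta-1,3,5-trien-1-yl}-6-oxocyclohex-1-en-1-yl]-4,6-dimethyldec-2-enamide | CCCC[C@H](C)C[C@@H](C)/C=C/C(=O)NC1=C[C@@](O)(/C=C/C=C/C=C/C(=O)NC2=C(O)CCC2=O)[C@H](O)CC1=O | target

The ring carbinol centre keeps the same spatial arrangement from 20 to 33; its descriptor reads R while the substituent is alkynyl or stannylvinyl and S in the target only because the CIP priorities change.

**Step count**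
Total: 19 steps. Longest linear sequence: 10 steps (steps 1–6, then 16–19).

**Three steps most likely to fail**

Step 9 (the new desymmetrisation). The risks are a racemic background cyclisation of silanol 19 (already possible during the basic work-up of step 8), low enantioselectivity with a silanol nucleophile, and erosion of ee by retro-Michael reaction, since ring-opening of 20 returns achiral 19. The fallback uses known chemistry, sets out from 17 and comes back at 20. Compound 17 is treated with phenylboronic acid and the same type of chiral amine–thiourea catalyst (whichever pseudoenantiomer gives F1; CH2Cl2, rt); the boronic acid hemiester of the tertiary alcohol adds to one enone arm, the known oxa-Michael desymmetrisation of p-quinols, and gives the cyclic boronate (3aR,7aR)-2-phenyl-7a-[(trimethylsilyl)ethynyl]-3a,7a-dihydro-1,3,2-benzodioxaborol-5(4H)-one F1. Exchange with pinacol (MeOH, rt) frees (4R,5R)-4,5-dihydroxy-4-[(trimethylsilyl)ethynyl]cyclohex-2-en-1-one F2, and tBu2Si(OTf)2 with 2,6-lutidine (CH2Cl2, 0 °C) closes the silylene to give 20.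

Step 16 (copper N-vinylation). The risks are base-induced opening of the β-siloxy ketone at 60 °C, conjugate addition of the diamine ligand to the unsaturated amide, and slow coupling of a primary enamide. The fallback builds the enamide by acylation instead; it sets out from 21 (and from 11 for the acyl part) and comes back at 30. Copper-catalysed azidation of the vinyl iodide (NaN3, CuI, sodium ascorbate, N,N′-dimethylethylenediamine, EtOH/H2O, rt) gives (3aR,7aR)-6-azido-2,2-di-tert-butyl-7a-[(trimethylsilyl)ethynyl]-3a,7a-dihydro-1,3,2-benzodioxasilol-5(4H)-one F3, and Staudinger reduction (PPh3, THF/H2O) gives (3aR,7aR)-6-amino-2,2-di-tert-butyl-7a-[(trimethylsilyl)ethynyl]-3a,7a-dihydro-1,3,2-benzodioxasilol-5(4H)-one F4, used at once. In parallel, cross-metathesis of 11 with acrylic acid (Hoveyda–Grubbs II, CH2Cl2, 40 °C) gives (2E,4R,6S)-4,6-dimethyldec-2-enoic acid F5, and oxalyl chloride with catalytic DMF gives (2E,4R,6S)-4,6-dimethyldec-2-enoyl chloride F6. Acylation of F4 with F6 (pyridine, CH2Cl2, 0 °C) gives 30.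

Step 18 (hydrostannylation). The risks are formation of the internal stannane, tin hydride conjugate reduction of the enone, and protodestannylation on silica. The fallback avoids tin; it sets out from 31 and comes back at 33. Lindlar semi-hydrogenation (H2, Pd/CaCO3–Pb, quinoline, EtOAc) gives (2E,4R,6S)-N-[(3S,4R)-3-ethenyl-3,4-dihydroxy-6-oxocyclohex-1-en-1-yl]-4,6-dimethyldec-2-enamide F7. A Heck reaction of this tertiary vinyl carbinol with iodide 29 (Pd(OAc)2, Ag2CO3, DMF, rt) gives the E-alkene directly, which is 33.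

**Further compounds**
F1 | step 9 | (3aR,7aR)-2-phenyl-7a-[(trimethylsilyl)ethynyl]-3a,7a-dihydro-1,3,2-benzodioxaborol-5(4H)-one | O=C1C=C[C@@](O2)(C#C[Si](C)(C)C)[C@H](OB2c3ccccc3)C1
F2 | step 9 | (4R,5R)-4,5-dihydroxy-4-[(trimethylsilyl)ethynyl]cyclohex-2-en-1-one | O=C1C=C[C@@](O)(C#C[Si](C)(C)C)[C@H](O)C1
F3 | step 16 | (3aR,7aR)-6-azido-2,2-di-tert-butyl-7a-[(trimethylsilyl)ethynyl]-3a,7a-dihydro-1,3,2-benzodioxasilol-5(4H)-one | O=C1C(N=[N+]=[N-])=C[C@@](O2)(C#C[Si](C)(C)C)[C@H](O[Si]2(C(C)(C)C)C(C)(C)C)C1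
F4 | step 16 | (3aR,7aR)-6-amino-2,2-di-tert-butyl-7a-[(trimethylsilyl)ethynyl]-3a,7a-dihydro-1,3,2-benzodioxasilol-5(4H)-one | O=C1C(N)=C[C@@](O2)(C#C[Si](C)(C)C)[C@H](O[Si]2(C(C)(C)C)C(C)(C)C)C1
F5 | step 16 | (2E,4R,6S)-4,6-dimethyldec-2-enoic acid | CCCC[C@H](C)C[C@@H](C)/C=C/C(O)=O
F6 | step 16 | (2E,4R,6S)-4,6-dimethyldec-2-enoyl chloride | CCCC[C@H](C)C[C@@H](C)/C=C/C(Cl)=O
F7 | step 18 | (2E,4R,6S)-N-[(3S,4R)-3-ethenyl-3,4-dihydroxy-6-oxocyclohex-1-en-1-yl]-4,6-dimethyldec-2-enamide | CCCC[C@H](C)C[C@@H](C)/C=C/C(=O)NC1=C[C@@](O)(C=C)[C@H](O)CC1=O
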